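**Plan**

1. Cembrane numbering is used for every compound (ring C1–C14; lactone carbons C15 and C16; methylene C17). Retrosynthetic cuts, in order: both C–O bonds of the C3–C4 oxirane; the C13 acetate and C15=C17; C10–C11 (as an alkene); O–C16 and C1–C15 of the lactone; C12–C13; C1–C2 and C9–C10.
2. Forward: geranyl acetate (C2–C9, both E-alkenes in place) gains a vinyl group at C9 and a C1/C14/C13 propenol unit at C2. The C14=C1 alkene is epoxidised, and C13 is oxidised and crotylated (C12, its methyl, C11).
3. Opening the oxirane at C1 with a C15–C16 ynol ether, then acid closure, gives the γ-lactone (first ring). Metathesis at C10=C11 closes the fourteen-membered carbocycle (second ring). The C3–C4 oxirane (third ring) comes last.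
4. Stereochemistry: the C3=C4 and C7=C8 geometries come from geranyl acetate. C14 and C1 come from a Sharpless epoxidation, with C1 inverted in the opening, which gives the cis-lactone. C13 and C12 come from a Brown (Z)-crotylboration, and C3 and C4 from the enzyme pocket.
5. Feature behind the last step: the diene precursor holds only two electron-rich alkenes. C3=C4 lies two carbons from the polar edge formed by the C1/C14-fused lactone ring and the C13 acetate. C7=C8 lies in the hydrocarbon half, and C15=C17 is electron-poor. A shaped active site can tell the three apart where a reagent in solution cannot.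

Key step: step 17

Assumption: the P450 BM3 variant of the last step is defined by function, not by sequence. It is the member of an active-site library that oxidises the 3Re,4Re face of C3=C4, and it has to be found by screening.
Assumption: the geometry of the C10=C11 alkene made by metathesis has no consequence; it is drawn E.

**Route**

Step 1
Reactants: 1 geranyl acetate
Product: 2 (2E,6E)-8-hydroxy-3,7-dimethylocta-2,6-dien-1-yl acetate
Conditions: SeO2 (cat.), t-BuOOH, salicylic acid (cat.), CH2Cl2, 0 °C to rt
Reagents that add atoms: tert-butyl hydroperoxide, CC(C)(C)OO (oxygen, passed on through SeO2)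
Why: Riley allylic oxidation (ene reaction, then [2,3]-sigmatropic shift) should strike the electron-rich terminal alkene at its E-methyl group, because C3=C4 is deactivated by the allylic acetate, so that C9 is oxidised and C7=C8 stays E.

Step 2
Reactants: 2 (2E,6E)-8-hydroxy-3,7-dimethylocta-2,6-dien-1-yl acetate
Product: 3 (2E,6E)-8-bromo-3,7-dimethylocta-2,6-dien-1-yl acetate
Conditions: CBr4, PPh3, CH2Cl2, 0 °C
Reagents that add atoms: carbon tetrabromide, BrC(Br)(Br)Br
Why: Appel reaction, in which bromide displaces the alkoxyphosphonium ion in an SN2 step at the primary allylic carbon, without allylic shift and without touching the acetate.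

Step 3
Reactants: 3 (2E,6E)-8-bromo-3,7-dimethylocta-2,6-dien-1-yl acetate
Product: 4 (2E,6E)-3,7-dimethyldeca-2,6,9-trien-1-yl acetate
Conditions: Bu3SnCH=CH2, Pd2(dba)3 (cat.), AsPh3 (cat.), THF, rt
Reagents that add atoms: tributyl(vinyl)stannane, C=C[Sn](CCCC)(CCCC)CCCC
Why: Stille coupling of an allylic bromide with a vinylstannane, in which zerovalent palladium inserts into C9–Br far faster than it ionises the C2 acetate in chloride-free THF, and reductive elimination at the primary allyl terminus should give the skipped diene with E geometry kept.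

Step 4
Reactants: 5 prop-2-yn-1-ol
Product: 6 (E)-3-(tributylstannyl)prop-2-en-1-ol
Conditions: Bu3SnH, AIBN (cat.), neat, 80 °C
Reagents that add atoms: tributyltin hydride, CCCC[SnH](CCCC)CCCC
Why: Radical hydrostannation of a terminal alkyne, in which reversible stannyl-radical addition at 80 °C funnels the adducts towards the thermodynamically preferred E-β-stannyl alkene, which is separated from its isomers by chromatography.

Step 5
Reactants: 4 (2E,6E)-3,7-dimethyldeca-2,6,9-trien-1-yl acetate; 6 (E)-3-(tributylstannyl)prop-2-en-1-ol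
Product: 7 (2E,5E,9E)-6,10-dimethyltrideca-2,5,9,12-tetraen-1-ol
Conditions: Pd(dba)2 (cat.), LiCl (3 equiv), DMF, rt
Reagents that add atoms: none
Why: Stille-type coupling of an allylic acetate with an alkenylstannane (ligand-free zerovalent palladium, chloride as promoter), in which C1–C2 should form only at the primary allyl terminus, both partners keep their E geometry and the free hydroxyl is tolerated.

Step 6
Reactants: 7 (2E,5E,9E)-6,10-dimethyltrideca-2,5,9,12-tetraen-1-ol
Product: 8 {(2S,3S)-3-[(2E,6E)-3,7-dimethyldeca-2,6,9-trien-1-yl]oxiran-2-yl}methanol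
Conditions: Ti(OiPr)4 (cat.), L-(+)-diethyl tartrate (cat.), t-BuOOH, 4 Å molecular sieves, CH2Cl2, −20 °C
Reagents that add atoms: tert-butyl hydroperoxide, CC(C)(C)OO
Why: Sharpless asymmetric epoxidation, in which only the alkene of the titanium-bound allylic alcohol is oxidised and L-(+)-tartrate directs oxygen to the face of the E-alkene that gives the (2S,3S)-oxirane, that is, the final 14R centre and a C1–O bond ready for inversion.

Step 7
Reactants: 8 {(2S,3S)-3-[(2E,6E)-3,7-dimethyldeca-2,6,9-trien-1-yl]oxiran-2-yl}methanol
Product: 9 (2R,3S)-3-[(2E,6E)-3,7-dimethyldeca-2,6,9-trien-1-yl]oxirane-2-carbaldehyde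
Conditions: TEMPO (cat.), PhI(OAc)2, CH2Cl2, rt
Reagents that add atoms: none
Why: Oxoammonium oxidation of a primary alcohol stops at the aldehyde under nearly neutral conditions that the oxirane and the skipped dienes should survive.

Step 8
Reactants: 9 (2R,3S)-3-[(2E,6E)-3,7-dimethyldeca-2,6,9-trien-1-yl]oxirane-2-carbaldehyde
Product: 11 (1R,2S)-1-{(2S,3S)-3-[(2E,6E)-3,7-dimethyldeca-2,6,9-trien-1-yl]oxiran-2-yl}-2-methylbut-3-en-1-ol, via O-borinate 10 (not isolated)
Conditions: cis-2-butene, n-BuLi, KOt-Bu, THF, −78 to −45 °C; (+)-Ipc2BOMe [from (−)-α-pinene], −78 °C; BF3·OEt2; 9, −78 °C; HOCH2CH2NH2, rt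
Reagents that add atoms: cis-2-butene, C/C=C\C; (+)-B-methoxydiisopinocampheylborane, COB([C@H]1C[C@H]2C[C@@H]([C@@H]1C)C2(C)C)[C@H]1C[C@H]2C[C@@H]([C@@H]1C)C2(C)C (its boryl group stays only in 10)
Why: Brown asymmetric crotylboration through a closed chair transition state, in which the Z-crotyl geometry gives the syn C12-methyl/C13-hydroxyl pair and the (−)-α-pinene-derived groups direct attack to the Re face of the aldehyde (13R), overriding the small intrinsic bias of a trans-epoxy aldehyde.

Step 9
Reactants: 11 (1R,2S)-1-{(2S,3S)-3-[(2E,6E)-3,7-dimethyldeca-2,6,9-trien-1-yl]oxiran-2-yl}-2-methylbut-3-en-1-ol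
Product: 12 tert-butyldimethylsilyl ether of 11 (C13–OTBS)
Conditions: TBSOTf, 2,6-lutidine, CH2Cl2, −78 °C
Reagents that add atoms: tert-butyldimethylsilyl triflate, CC(C)(C)[Si](C)(C)OS(=O)(=O)C(F)(F)F
Why: Silylation with a silyl triflate and a hindered base protects the crowded C13 hydroxyl at low temperature, blocks Payne migration, and supplies the bulk and inductive pull that steer the next step.

Step 10
Reactants: 12 tert-butyldimethylsilyl ether of 11
Product: 13 (3S,4R,5R,6S,8E,12E)-4-(tert-butyldimethylsilyloxy)-6-(ethoxyethynyl)-3,9,13-trimethylhexadeca-1,8,12,15-tetraen-5-ol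
Conditions: HC≡COEt, n-BuLi, THF, −78 °C; BF3·OEt2; 12, −78 °C
Reagents that add atoms: ethoxyacetylene, C#COCC
Why: BF3-assisted alkynylation of an epoxide (Yamaguchi-type opening), in which SN2 attack with inversion should occur at C1, the oxirane carbon remote from the bulky and inductively deactivating C13 silyloxy branch, placing C15 anti to the C14 oxygen as the cis-lactone requires.

Step 11
Reactants: 13 (3S,4R,5R,6S,8E,12E)-4-(tert-butyldimethylsilyloxy)-6-(ethoxyethynyl)-3,9,13-trimethylhexadeca-1,8,12,15-tetraen-5-ol
Product: 14 (4S,5R)-5-[(1R,2S)-1-(tert-butyldimethylsilyloxy)-2-methylbut-3-en-1-yl]-4-[(2E,6E)-3,7-dimethyldeca-2,6,9-trien-1-yl]dihydrofuran-2(3H)-one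
Conditions: p-TsOH·H2O (cat.), THF/H2O, rt
Reagents that add atoms: water, O
Why: Acid-catalysed addition of the C14 hydroxyl to the protonated ynol ether and hydrolysis of the resulting cyclic ketene acetal give the γ-lactone without breaking a bond to any stereocentre, so C13 and C2 end up cis on the ring.

Step 12
Reactants: 14 (4S,5R)-5-[(1R,2S)-1-(tert-butyldimethylsilyloxy)-2-methylbut-3-en-1-yl]-4-[(2E,6E)-3,7-dimethyldeca-2,6,9-trien-1-yl]dihydrofuran-2(3H)-one
Product: 15 (1S,3E,7E,10E,12S,13R,14R)-13-(tert-butyldimethylsilyloxy)-17-norcembra-3,7,10-trien-16,14-olide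
Conditions: RuCl2(=CHPh)(PCy3)(H2IMes) (second-generation Grubbs catalyst, 10 mol %), toluene (0.5 mM), 80–110 °C, argon sparge
Reagents that add atoms: none
Why: Ring-closing metathesis of two monosubstituted alkenes, in which the catalyst should load on the unhindered C10 terminus (from which no small ring can form, since an E C7=C8 bond cannot sit in a seven-membered ring) and then close the fourteen-membered ring onto the C11 vinyl group, a pairing of skipped-diene terminus and methyl-branched vinyl group that is well known from macrolide work.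

Step 13
Reactants: 15 (1S,3E,7E,10E,12S,13R,14R)-13-(tert-butyldimethylsilyloxy)-17-norcembra-3,7,10-trien-16,14-olide
Product: 16 (1S,3E,7E,12S,13R,14R)-13-(tert-butyldimethylsilyloxy)-17-norcembra-3,7-dien-16,14-olide
Conditions: 2,4,6-triisopropylbenzenesulfonyl hydrazide, Et3N, ClCH2CH2Cl, 50 °C
Reagents that add atoms: none
Why: Diimide reduction transfers two hydrogens in a concerted syn step and discriminates sharply by substitution, so the 1,2-disubstituted C10=C11 bond should be saturated while both trisubstituted alkenes survive.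

Step 14
Reactants: 16 (1S,3E,7E,12S,13R,14R)-13-(tert-butyldimethylsilyloxy)-17-norcembra-3,7-dien-16,14-olide
Product: 19 (1S,3E,7E,12S,13R,14R)-13-(tert-butyldimethylsilyloxy)cembra-3,7,15(17)-trien-16,14-olide, via Mannich base 17 (not isolated), via methiodide 18 (not isolated)
Conditions: LiN(iPr)2, THF, −78 °C; CH2=NMe2+ I−, −78 °C to rt; MeI, rt; aq NaHCO3, CH2Cl2, rt
Reagents that add atoms: N,N-dimethylmethyleneiminium iodide (Eschenmoser's salt), C=[N+](C)C.[I-]; iodomethane, CI (its methyl group stays only in 18)
Why: Kinetic deprotonation at C15 (the only site acidic enough), Mannich reaction with Eschenmoser's salt, quaternisation and Hofmann-type β-elimination make up the standard α-methylenation of γ-lactones, and the transient C15 centre is erased.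

Step 15
Reactants: 19 (1S,3E,7E,12S,13R,14R)-13-(tert-butyldimethylsilyloxy)cembra-3,7,15(17)-trien-16,14-olide
Product: 20 (1S,3E,7E,12S,13R,14R)-13-hydroxycembra-3,7,15(17)-trien-16,14-olide
Conditions: HF·pyridine, THF, 0 °C to rt
Reagents that add atoms: none
Why: Fluoride-driven cleavage of the silyl ether under mildly acidic conditions spares the base-sensitive methylene lactone and gives the lactone no chance to migrate to O13.

Step 16
Reactants: 20 (1S,3E,7E,12S,13R,14R)-13-hydroxycembra-3,7,15(17)-trien-16,14-olide
Product: 21 3,4-deoxyeupalmerin acetate, (1S,3E,7E,12S,13R,14R)-13-acetoxycembra-3,7,15(17)-trien-16,14-olide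
Conditions: Ac2O, pyridine, DMAP (cat.), CH2Cl2, rt
Reagents that add atoms: acetic anhydride, CC(=O)OC(C)=O
Why: DMAP-catalysed acylation esterifies the hindered secondary alcohol without touching a stereocentre.

Step 17
Reactants: 21 3,4-deoxyeupalmerin acetate
Product: 22 eupalmerin acetate, (1S,3R,4R,7E,12S,13R,14R)-13-acetoxy-3,4-epoxycembra-7,15(17)-dien-16,14-olide
Conditions: purified cytochrome P450 BM3 variant, NADP+ (cat.), glucose dehydrogenase, D-glucose, air, K2HPO4/KH2PO4 buffer pH 7.5, 2% DMSO, 25 °C
Reagents that add atoms: dioxygen, O=O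
Why: The haem iron is reduced by NADPH (recycled by glucose dehydrogenase), binds O2 and is converted into a tetravalent iron–oxo porphyrin radical cation, which passes its single oxygen atom to the alkene held above it. The closest known reaction type is the epoxidation of E-trisubstituted alkenes of acyclic and macrocyclic terpenoids, fourteen-membered cembranoid alcohols included, by engineered variants of this same enzyme. The oxirane closes by a suprafacial [2+1] oxygen-atom transfer in which both C–O bonds come from one oxygen, so the E geometry is carried into the trans relation of C2 and C5. C3 and C4 are thus fixed relative to each other by the alkene and in the absolute sense (3R,4R, attack on the 3Re,4Re face) by the chiral pocket alone, since C1 is too remote and the ring too mobile to help. The step needs site selectivity for C3=C4 over C7=C8 and chemoselectivity over C15=C17 and over allylic C–H hydroxylation; the substrate offers an electron-poor and therefore inert methylene lactone, and a polar lactone–acetate edge next to C3=C4 only, which gives the pocket a handle to orient the ring. The variant is picked by screening active-site libraries (positions 75, 78, 87, 263 and 328) against 21 with LC–MS read-out.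

**Compound list**

1 | geranyl acetate | CC(C)=CCC/C(C)=C/COC(C)=O | starting material
2 | (2E,6E)-8-hydroxy-3,7-dimethylocta-2,6-dien-1-yl acetate | OC/C(C)=C/CC/C(C)=C/COC(C)=O | intermediate
3 | (2E,6E)-8-bromo-3,7-dimethylocta-2,6-dien-1-yl acetate | BrC/C(C)=C/CC/C(C)=C/COC(C)=O | intermediate
4 | (2E,6E)-3,7-dimethyldeca-2,6,9-trien-1-yl acetate | C=CC/C(C)=C/CC/C(C)=C/COC(C)=O | intermediate
5 | prop-2-yn-1-ol | C#CCO | starting material
6 | (E)-3-(tributylstannyl)prop-2-en-1-ol | CCCC[Sn](CCCC)(CCCC)/C=C/CO | intermediate
7 | (2E,5E,9E)-6,10-dimethyltrideca-2,5,9,12-tetraen-1-ol | OC/C=C/C/C=C(\C)CC/C=C(\C)CC=C | intermediate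
8 | {(2S,3S)-3-[(2E,6E)-3,7-dimethyldeca-2,6,9-trien-1-yl]oxiran-2-yl}methanol | OC[C@@H]1O[C@H]1C/C=C(\C)CC/C=C(\C)CC=C | intermediate
9 | (2R,3S)-3-[(2E,6E)-3,7-dimethyldeca-2,6,9-trien-1-yl]oxirane-2-carbaldehyde | O=C[C@@H]1O[C@H]1C/C=C(\C)CC/C=C(\C)CC=C | intermediate
10 | O-(diisopinocampheylboryl) derivative of 11 | C=C[C@H](C)[C@@H](OB([C@H]2C[C@H]3C[C@@H]([C@@H]2C)C3(C)C)[C@H]2C[C@H]3C[C@@H]([C@@H]2C)C3(C)C)[C@@H]1O[C@H]1C/C=C(\C)CC/C=C(\C)CC=C | intermediate
11 | (1R,2S)-1-{(2S,3S)-3-[(2E,6E)-3,7-dimethyldeca-2,6,9-trien-1-yl]oxiran-2-yl}-2-methylbut-3-en-1-ol | C=C[C@H](C)[C@@H](O)[C@@H]1O[C@H]1C/C=C(\C)CC/C=C(\C)CC=C | intermediate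
12 | tert-butyldimethylsilyl ether of 11 | C=C[C@H](C)[C@@H](O[Si](C)(C)C(C)(C)C)[C@@H]1O[C@H]1C/C=C(\C)CC/C=C(\C)CC=C | intermediate
13 | (3S,4R,5R,6S,8E,12E)-4-(tert-butyldimethylsilyloxy)-6-(ethoxyethynyl)-3,9,13-trimethylhexadeca-1,8,12,15-tetraen-5-ol | C=C[C@H](C)[C@@H](O[Si](C)(C)C(C)(C)C)[C@H](O)[C@H](C#COCC)C/C=C(\C)CC/C=C(\C)CC=C | intermediate
14 | (4S,5R)-5-[(1R,2S)-1-(tert-butyldimethylsilyloxy)-2-methylbut-3-en-1-yl]-4-[(2E,6E)-3,7-dimethyldeca-2,6,9-trien-1-yl]dihydrofuran-2(3H)-one | C=C[C@H](C)[C@@H](O[Si](C)(C)C(C)(C)C)[C@@H]1OC(=O)C[C@@H]1C/C=C(\C)CC/C=C(\C)CC=C | intermediate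
15 | (1S,3E,7E,10E,12S,13R,14R)-13-(tert-butyldimethylsilyloxy)-17-norcembra-3,7,10-trien-16,14-olide | C1C(=O)O[C@H]2[C@H](O[Si](C)(C)C(C)(C)C)[C@@H](C)/C=C/C/C(C)=C/CC/C(C)=C/C[C@@H]12 | intermediate
16 | (1S,3E,7E,12S,13R,14R)-13-(tert-butyldimethylsilyloxy)-17-norcembra-3,7-dien-16,14-olide | C1C(=O)O[C@H]2[C@H](O[Si](C)(C)C(C)(C)C)[C@@H](C)CCC/C(C)=C/CC/C(C)=C/C[C@@H]12 | intermediate
17 | 15-(dimethylaminomethyl) derivative of 16 (C15 epimers, configuration without consequence) | CN(C)CC1C(=O)O[C@H]2[C@H](O[Si](C)(C)C(C)(C)C)[C@@H](C)CCC/C(C)=C/CC/C(C)=C/C[C@@H]12 | intermediate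
18 | trimethylammonium iodide derived from 17 | C[N+](C)(C)CC1C(=O)O[C@H]2[C@H](O[Si](C)(C)C(C)(C)C)[C@@H](C)CCC/C(C)=C/CC/C(C)=C/C[C@@H]12.[I-] | intermediate
19 | (1S,3E,7E,12S,13R,14R)-13-(tert-butyldimethylsilyloxy)cembra-3,7,15(17)-trien-16,14-olide | C=C1C(=O)O[C@H]2[C@H](O[Si](C)(C)C(C)(C)C)[C@@H](C)CCC/C(C)=C/CC/C(C)=C/C[C@@H]12 | intermediate
20 | (1S,3E,7E,12S,13R,14R)-13-hydroxycembra-3,7,15(17)-trien-16,14-olide | C=C1C(=O)O[C@H]2[C@H](O)[C@@H](C)CCC/C(C)=C/CC/C(C)=C/C[C@@H]12 | intermediate
21 | 3,4-deoxyeupalmerin acetate | C=C1C(=O)O[C@H]2[C@H](OC(C)=O)[C@@H](C)CCC/C(C)=C/CC/C(C)=C/C[C@@H]12 | intermediate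
22 | eupalmerin acetate | C=C1C(=O)O[C@H]2[C@H](OC(C)=O)[C@@H](C)CCC/C(C)=C/CC[C@@]3(C)O[C@@H]3C[C@@H]12 | target

**Step count and risks**

Total step count: 17. Longest linear sequence: 16 (steps 1–3 and 5–17, from geranyl acetate).

Steps most likely to fail:

First, step 17.
- What may go wrong: the screening may not deliver a variant that combines site and face selectivity. Oxygen may go to C7=C8 or to both alkenes, and allylic C–H hydroxylation may compete. The poorly soluble substrate may uncouple NADPH consumption from oxidation, and conjugate addition of protein thiols to C17 may inactivate the enzyme.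
- Fallback: it sets out from 21 and comes back at 22, and it replaces pocket control by reagent control. A Shi epoxidation (D-fructose-derived ketone, KHSO5 as Oxone, 2KHSO5·KHSO4·K2SO4, K2CO3 buffer, MeCN/dimethoxymethane/water, 0 °C) generates a chiral dioxirane. Its spiro transition state gives (R,R)-oxiranes from E-trisubstituted alkenes, and because it is electrophilic it leaves C15=C17 alone.
- Limit of the fallback: the dioxirane cannot tell C3=C4 from C7=C8. It is therefore run to partial conversion, the mono-epoxides are separated by chromatography and unreacted 21 is recycled. No new compound lies on this path (F0).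

Second, step 12.
- What may go wrong: alkylidene transfer to the hindered C11 vinyl group may be followed by capture of the nearby C3=C4 bond, which closes a seven-membered ring with loss of the C4–C10 chain. Alternatively, slow closure onto the hindered vinyl group may let oligomerisation win.
- Fallback: it sets out from 12 and comes back at 16, and it changes the order of ring formation to macrocycle before lactone. In oxirane 12, C13 and C2 stand trans on the three-membered ring, so the seven-membered closure would require a trans-fused bicycle and is shut off.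
- Sequence: metathesis of 12 under the conditions of step 12 gives the macrocyclic epoxy triene F1. Diimide as in step 13 gives the macrocyclic epoxy diene F2. The ring is large enough for the trans C14–C1 unit to turn its back side outwards, so BF3-assisted opening with lithium ethoxyacetylide at C1 gives the macrocyclic hydroxy ynol ether F3. Catalytic p-TsOH in wet THF then closes the lactone to 16.

Third, step 10.
- What may go wrong: attack on the internal oxirane may be sluggish and regiocontrol may erode. The Lewis acid may trigger hydride shift, participation of the homoallylic C3=C4 bond, or silyl migration.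
- Fallback: it sets out from 12 and comes back at 14, and it avoids any Lewis acid by using a soft enolate. Sodium dimethyl malonate (NaH, dimethyl malonate, DMF, 80 °C) opens the oxirane at C1 with inversion. The released C14 alkoxide closes onto one ester to give the α-methoxycarbonyl lactone F4. Krapcho demethoxycarbonylation (LiCl, wet DMSO, 140 °C) then gives 14.

**Further compounds**

F0 | step 17 | none | none
F1 | step 12 | (1S,14R)-1,14-epoxy macrocyclic triene: fourteen-membered ring with trans-oxirane at C14–C1, E-alkenes at C3, C7 and C10, 12S-methyl, 13R-OTBS | C[C@H]1/C=C/C/C(C)=C/CC/C(C)=C/C[C@@H]2O[C@H]2[C@@H]1O[Si](C)(C)C(C)(C)C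
F2 | step 12 | 10,11-dihydro derivative of F1 | C[C@H]1CCC/C(C)=C/CC/C(C)=C/C[C@@H]2O[C@H]2[C@@H]1O[Si](C)(C)C(C)(C)C
F3 | step 12 | macrocyclic (1S,12S,13R,14R)-1-(ethoxyethynyl)-14-hydroxy-13-OTBS diene | C[C@H]1CCC/C(C)=C/CC/C(C)=C/C[C@@H](C#COCC)[C@@H](O)[C@@H]1O[Si](C)(C)C(C)(C)C
F4 | step 10 | 3-methoxycarbonyl derivative of lactone 14 (C15 epimers) | C=C[C@H](C)[C@@H](O[Si](C)(C)C(C)(C)C)[C@@H]1OC(=O)C(C(=O)OC)[C@@H]1C/C=C(\C)CC/C=C(\C)CC=C
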